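The readings were generated by integration on assumed constants.

A nearly straight run of readings tempts one to carry its slope over to another flask, and that is the pitfall here.

| flask | Sub | Cat | time |
|---|---|---|---|
| autumn | 150 mM | 0.750 mM |  |
| midnight | 90.0 mM | 0.750 mM |  |
| summer | 150 mM | 1.10 mM |  |
| noon | 220 mM | 0.750 mM |  |
| spring | 50.0 mM | 2.30 mM | 11 min |

| run | time / min | [Sub] / mM |
|---|---|---|
| autumn run | 1.4 | 139.8 |
| autumn run | 2.8 | 128.3 |
| autumn run | 4.1 | 118.2 |
| autumn run | 5.5 | 106.8 |
| autumn run | 6.9 | 96.2 |
| autumn run | 8.2 | 85.4 |
| autumn run | 9.6 | 74.9 |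
| autumn run | 11 | 65.3 |
| midnight run | 1.4 | 83.2 |
| midnight run | 2.8 | 76.1 |
| midnight run | 4.1 | 70.1 |
| midnight run | 5.5 | 63.6 |
| midnight run | 6.9 | 58.3 |
| midnight run | 8.2 | 53.2 |
| midnight run | 9.6 | 48.8 |
| midnight run | 11 | 44.9 |
| summer run | 1.4 | 135.0 |
| summer run | 2.8 | 120.5 |
| summer run | 4.1 | 105.1 |
| summer run | 5.5 | 90.5 |
| summer run | 6.9 | 77.9 |
| summer run | 8.2 | 67.1 |
| summer run | 9.6 | 56.4 |
| summer run | 11 | 45.7 |
| noon run | 1.4 | 206.8 |
| noon run | 2.8 | 191.4 |
| noon run | 4.1 | 175.1 |
| noon run | 5.5 | 155.4 |
| noon run | 6.9 | 136.1 |
| noon run | 8.2 | 118.0 |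
| noon run | 9.6 | 98.9 |
| noon run | 11 | 81.1 |

(each reading ± 0.4 mM)

- Overall: Sub -> Prd, with Cat as catalyst.
- Constant volume, constant temperature.
- A reading of a species includes what of it is bound.
- An order is taken over about fifteen percent of the charge, up and down.

* the exponent of [Cat] in the starting rate at the charge of the autumn run (at the point where two percent of the Sub have become Prd)
* the exponent of [Sub] in the starting rate at the charge of the autumn run (at the point where two percent of the Sub have become Prd) (one fixed amount of Prd, the same in the runs compared)
* the midnight run starts with 60.0 mM less of Sub than the autumn run, and with no Prd. Compared where both hold the same amount of Sub, once fifteen percent of what the midnight run was charged with has turned into Prd, is the midnight run faster, slower or alike (within a tenth)?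
* Sub in the spring run at 11 min, as a share of the Sub charged

My colleague and I agree that Sub is heading for zero in the spring run and that loss scales with Cat: summer's first drop is 1.47 times autumn's, for a Cat ratio of 1.47. We part on how zero is approached.

She holds to the line. The autumn run loses 7.70 mM min⁻¹ on average, so the Cat of the spring run makes that 23.6 mM min⁻¹. On her line the spring run is empty at 2.12 min, earlier than the time asked.

I hold to a clock. In the midnight run, the lowest charge of Sub among the runs with readings, the loss falls from 4.86 mM min⁻¹ in the first interval to 2.79 mM min⁻¹ in the last, slower as Sub thins. So at low Sub I treat the decay as pseudo-first-order, with a fixed time for each halving.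

If loss scales with Cat, then at low Sub that time multiplied by the Cat charged should stay constant. I call this the halving product, and from the first midnight interval it reads 0.556 M·s. The scatter is 5.88 % of that drop, so it is a reading and no better.

Dividing by the Cat of the spring run gives a halving time of 4.03 min. The time asked holds 2.73 halvings, which by my reckoning leaves 15.1 % of the Sub charged in the spring run.

The forecast takes the clock side with a different number: exponents of 0.8 for Cat and 0.65 for Sub, midnight slower, and 17 % left in the spring run (range 9 % to 27 %), reckoned “with little activation at low Sub”.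

The simulation gives exponents of 0.97 for Cat and 0.64 for Sub, midnight slower, and 14.9 % of the charge left in the spring run, which is no empty flask. The steps behind the readings are these.

    Cat + Sub ⇌ Cat.Sub, settled at all times (4.910 L mol⁻¹)
    Cat.Sub → Prd + Cat (22.74 min⁻¹)
    Sub + Prd → 2 Prd (0.8340 L mol⁻¹ min⁻¹)
    Cat → Z (0.09660 min⁻¹)

Taken on a fixed clock, that share of the spring run is a halving time of 4.01 min. The line keeps its ground in the autumn run, which loses 7.29 mM min⁻¹ in its first interval and 6.86 mM min⁻¹ in its last. Put to the summer run, the halving product gives 8.42 min, while Prd there reaches half the Sub charged at 7.22 min, sooner.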